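**Assumption:** the SMILES encodes the all-trans cyclobutane with the aminoimidazole-bearing carbons S and the CH2N-bearing carbons R, i.e. (1R,2S,3S,4R) in sceptrin numbering. The route is racemic up to a resolution; which separated antipode is the (1R,2R,3S,4S) one is assigned by anomalous-dispersion X-ray of bromide 8.

## Retrosynthetic overview

1. Target ⇐ hydrazinolysis of two imidazo[1,2-a]pyrimidines (masked 2-aminoimidazoles) in bis-amide 10.
2. 10 ⇐ two successive N-acylations of the C2-symmetric diamine 6. The two CH2NH2 arms are homotopic, so mono-acylation gives one mono-amide whichever nitrogen reacts.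
3. 6 ⇐ enantiopure bis-Boc cyclobutane 5 ⇐ resolution of the racemic all-trans head-to-head dimer 4.
4. 4 ⇐ sensitized [2+2] photodimerization of alkenyl-imidazopyrimidine 3. This is the only ring-forming step; the heteroaromatic rings are bought preformed and unmasked last.
5. 3 ⇐ Heck coupling of 3-bromoimidazo[1,2-a]pyrimidine with N-Boc-allylamine.

## Forward route

**Step 1**
Reactants: 1, 3-bromoimidazo[1,2-a]pyrimidine; 2, tert-butyl allylcarbamate (N-Boc-allylamine, 1.5 equiv)
Product: 3, tert-butyl (E)-[3-(imidazo[1,2-a]pyrimidin-3-yl)allyl]carbamate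
Conditions: Pd(OAc)2 (5 mol %), P(o-tol)3 (12 mol %), Et3N, DMF, 90 °C
Reagents that add atoms: tert-butyl allylcarbamate (2), C=CCNC(=O)OC(C)(C)C
Why: Mizoroki–Heck reaction; syn-insertion then β-hydride elimination toward the heteroaryl-bearing carbon gives the conjugated E-alkene, and no stereocentre is formed.

**Step 2**
Reactants: 3 (two molecules)
Product: 4, racemic di-tert-butyl {[(1R*,2R*,3S*,4S*)-3,4-di(imidazo[1,2-a]pyrimidin-3-yl)cyclobutane-1,2-diyl]bis(methylene)}dicarbamate (head-to-head, every substituent trans to both neighbours)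
Conditions: fac-Ir(ppy)3 (1–2 mol %), degassed MeOH, 0.3–0.5 M, 450 nm LEDs, rt; chromatography to remove minor diastereomers
Reagents that add atoms: none
Why: Triplet-sensitized intermolecular [2+2] photodimerization, as used for the closely related bromopyrrole-amide monomer. The first bond forms between the two CH2N-bearing alkene carbons, giving a bis(heteroaryl-stabilized) 1,4-biradical (hence head-to-head), and this long-lived biradical closes to the least hindered all-trans ring, setting all four stereocentres relative to one another.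

**Step 3**
Reactants: 4 (racemate)
Product: 5, di-tert-butyl {[(1R,2R,3S,4S)-3,4-di(imidazo[1,2-a]pyrimidin-3-yl)cyclobutane-1,2-diyl]bis(methylene)}dicarbamate (single enantiomer)
Conditions: preparative chiral SFC (immobilized amylose phase, CO2/MeOH with 0.1% Et2NH); the antipode is set aside
Reagents that add atoms: none
Why: Chromatographic resolution of a neutral C2-symmetric bis-carbamate fixes the absolute configuration, and none of the four ring C–H centres is epimerizable in the later steps.

**Step 4**
Reactants: 5
Product: 6, [(1R,2R,3S,4S)-3,4-di(imidazo[1,2-a]pyrimidin-3-yl)cyclobutane-1,2-diyl]dimethanamine (free base)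
Conditions: TFA/CH2Cl2 (1:3), 0 °C to rt; basic ion-exchange work-up
Reagents that add atoms: none
Why: Acidolytic Boc cleavage; the imidazopyrimidines are acid-stable and the stereocentres are untouched.

**Step 5**
Reactants: 6 (2 equiv, excess recovered); 7, 1-(4-bromo-1H-pyrrol-2-yl)-2,2,2-trichloroethan-1-one (1 equiv, slow addition)
Product: 8, N-{[(1R,2R,3S,4S)-2-(aminomethyl)-3,4-di(imidazo[1,2-a]pyrimidin-3-yl)cyclobutyl]methyl}-4-bromo-1H-pyrrole-2-carboxamide
Conditions: i-Pr2NEt, DMF, 0 °C to rt; separate from recovered 6 and the bis-amide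
Reagents that add atoms: 4-bromo-2-(trichloroacetyl)pyrrole (7), O=C(c1cc(Br)c[nH]1)C(Cl)(Cl)Cl (delivers the 4-bromopyrrole-2-carbonyl group; CHCl3 is lost)
Why: Haloform-type amine acylation by a trichloromethyl ketone, selective for the primary alkylamine; because the two amines are related by the C2 axis, statistical mono-acylation gives a single constitutional and stereo-isomer.

**Step 6**
Reactants: 8; 9, 2,2,2-trichloro-1-(1H-pyrrol-2-yl)ethan-1-one (1.5 equiv)
Product: 10, N-{[(1R,2S,3S,4R)-4-{[(4-bromo-1H-pyrrole-2-carbonyl)amino]methyl}-2,3-di(imidazo[1,2-a]pyrimidin-3-yl)cyclobutyl]methyl}-1H-pyrrole-2-carboxamide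
Conditions: Et3N, DMF, rt to 40 °C
Reagents that add atoms: 2-(trichloroacetyl)pyrrole (9), O=C(c1ccc[nH]1)C(Cl)(Cl)Cl
Why: The same haloform-type acylation on the remaining primary amine; the existing amide, aryl bromide and imidazopyrimidines are inert.

**Step 7**
Reactants: 10
Product: 11, desbromosceptrin, N-{[(1R,2S,3S,4R)-2,3-bis(2-amino-1H-imidazol-5-yl)-4-{[(4-bromo-1H-pyrrole-2-carbonyl)amino]methyl}cyclobutyl]methyl}-1H-pyrrole-2-carboxamide
Conditions: N2H4·H2O (excess), EtOH, 80–90 °C; reverse-phase HPLC (0.1% TFA), isolated as the bis-TFA salt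
Reagents that add atoms: none (hydrazine leaves with the C5–C6–C7 unit as pyrazole)
Why: Hydrazinolytic cleavage of the pyrimidine ring unmasks each 2-aminoimidazole (the former C3 substituent ends up at imidazole C4/5); secondary pyrrole amides and the aryl bromide survive, and no stereocentre is involved.

## Compound list

1 | 3-bromoimidazo[1,2-a]pyrimidine | Brc1cnc2ncccn12 | starting material
2 | tert-butyl allylcarbamate | C=CCNC(=O)OC(C)(C)C | starting material
3 | tert-butyl (E)-[3-(imidazo[1,2-a]pyrimidin-3-yl)allyl]carbamate | CC(C)(C)OC(=O)NC/C=C/c1cnc2ncccn12 | intermediate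
4 | racemic all-trans head-to-head bis-Boc photodimer (one enantiomer drawn) | c1cnc2ncc([C@H]3[C@H](CNC(=O)OC(C)(C)C)[C@@H](CNC(=O)OC(C)(C)C)[C@@H]3c3cnc4ncccn34)n2c1 | intermediate
5 | (1R,2R,3S,4S) bis-Boc dimer, single enantiomer | c1cnc2ncc([C@H]3[C@H](CNC(=O)OC(C)(C)C)[C@@H](CNC(=O)OC(C)(C)C)[C@@H]3c3cnc4ncccn34)n2c1 | intermediate
6 | [(1R,2R,3S,4S)-3,4-di(imidazo[1,2-a]pyrimidin-3-yl)cyclobutane-1,2-diyl]dimethanamine | c1cnc2ncc([C@H]3[C@H](CN)[C@@H](CN)[C@@H]3c3cnc4ncccn34)n2c1 | intermediate
7 | 1-(4-bromo-1H-pyrrol-2-yl)-2,2,2-trichloroethan-1-one | O=C(c1cc(Br)c[nH]1)C(Cl)(Cl)Cl | starting material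
8 | mono-(4-bromopyrrole) amide of diamine 6 | c1cnc2ncc([C@H]3[C@H](CN)[C@@H](CNC(=O)c4cc(Br)c[nH]4)[C@@H]3c3cnc4ncccn34)n2c1 | intermediate
9 | 2,2,2-trichloro-1-(1H-pyrrol-2-yl)ethan-1-one | O=C(c1ccc[nH]1)C(Cl)(Cl)Cl | starting material
10 | mixed pyrrole / 4-bromopyrrole bis-amide, bis(imidazopyrimidine) | c1cnc2ncc([C@H]3[C@H](CNC(=O)c4ccc[nH]4)[C@@H](CNC(=O)c4cc(Br)c[nH]4)[C@@H]3c3cnc4ncccn34)n2c1 | intermediate
11 | desbromosceptrin | Nc1ncc([C@H]2[C@H](CNC(=O)c3ccc[nH]3)[C@@H](CNC(=O)c3cc(Br)c[nH]3)[C@@H]2c2cnc(N)[nH]2)[nH]1 | target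

## Summary

Total steps: 7. Longest linear sequence: 7 (fully linear from 1 and 2).

Steps most likely to fail, with a fallback that changes the approach:

1. **Step 2, photodimerization** (E/Z isomerization outcompeting dimerization, modest yield, diastereomer mixtures). Fallback: start from a preformed ring, commercial cis,trans,cis-cyclobutane-1,2,3,4-tetracarboxylic dianhydride. Cinchona-alkaloid double methanolysis gives the C2-symmetric diacid-diester, NaOMe epimerizes only the ester-bearing carbons to the all-trans isomer, the acid arms go to CH2N3 (BH3, then Mitsunobu azidation), and the ester arms go to chloromethyl ketones and then masked aminoimidazoles.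
2. **Step 3, resolution** (poor separation, 50% ceiling, assignment of the antipode). Fallback: make the cycloaddition diastereoselective. Join two molecules of 3 through their carbamate nitrogens with an enantiopure C2-symmetric diacyl tether (tartrate acetonide diacid chloride, giving N-acyl-N-Boc imides), run the [2+2] intramolecularly, and cleave the activated imides with LiOH/H2O2 to release 5. The asymmetric dianhydride route in item 1 is a second alternative.
3. **Step 5, statistical mono-acylation** (over-acylation, tedious separation of polar amines). Fallback: differentiate the arms at ring formation by a crossed [2+2] between 3 and its N-(4-bromopyrrole-2-carbonyl) analogue (from 3 by Boc removal and acylation with 7). The Boc/amide heterodimer then needs only resolution, Boc removal and one acylation with 9.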